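**Strategy**

The furanone ring B is disconnected at its aryl ether bond O1–C7a. The C3 ketone, attached to C3a of benzene ring A, is ortho to C7a and adjacent to C2: it acidifies C2–H and activates a fluoride on C7a for ipso substitution. In the key step the acyclic 2-fluoro-6-methylphenyl ketone 11, which already carries the whole (8′R)-hydroxylated sesquiterpenoid chain, is oxygenated at C2 through its enolate, and the alkoxide so formed closes ring B by SNAr at C7a in the same flask. The chain is built from geranyl acetate and attached by Pd-catalysed allylation of a β-keto sulfone; a final reagent-controlled enolate hydroxylation sets the C2 hemiketal.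

Key step: step 7

Numbering: ring atoms carry the target numbering (O1, C2, C3, C3a, C4–C7, C7a); chain atoms are C1′–C12′, C1′ being bonded to C2.

Remark: C2 is a hemiketal carbon that can epimerise by ring opening to the 2-hydroxyaryl 1,2-diketone, so it is created last under kinetic reagent control and is assumed to be configurationally stable when the product is kept cold, neutral and aprotic.

**Route**

Step 1
Reactants: 1 geranyl acetate
Product: 3 (2E,6E)-3,7-dimethyl-8-oxoocta-2,6-dien-1-yl acetate, via (2E,6E)-8-hydroxy-3,7-dimethylocta-2,6-dien-1-yl acetate 2 (not isolated)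
Conditions: SeO2 (cat.), t-BuOOH, salicylic acid (cat.), CH2Cl2, 25 °C; filter; then MnO2, CH2Cl2, 25 °C
Reagents that add atoms: tert-butyl hydroperoxide, CC(C)(C)OO (terminal oxygen source, relayed by SeO2)
Why: Riley-type allylic oxidation (ene reaction then [2,3]-shift) should select the (E)-methyl of the trisubstituted alkene remote from the acetate, and MnO2 should then converge the allylic alcohol to the (E)-enal without touching the 2,3-alkene.

Step 2
Reactants: 3 (2E,6E)-3,7-dimethyl-8-oxoocta-2,6-dien-1-yl acetate
Product: 5 (2E,6E,8R)-8-hydroxy-3,7-dimethylundeca-2,6,10-trien-1-yl acetate, via O-diisopinocampheylboryl homoallylic ether 4 (not isolated)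
Conditions: (+)-Ipc2BOMe, CH2=CHCH2MgBr, Et2O, 0 °C (salts removed); 3, Et2O, −100 °C; then 30% H2O2, NaHCO3 (aq), 0 °C
Reagents that add atoms: allylmagnesium bromide, C=CC[Mg]Br, delivered as (+)-B-allyldiisopinocampheylborane made in the flask, C=CCB([C@@H]1[C@@H](C)[C@@H]2C[C@H](C1)C2(C)C)[C@@H]1[C@@H](C)[C@@H]2C[C@H](C1)C2(C)C
Why: Brown asymmetric allylboration through a chair-like six-membered transition state should deliver allyl from the (−)-α-pinene-derived reagent to the Re face of the enal carbonyl in a 1,2-sense, setting C8′ as R, while the acetate is inert to the salt-free allylborane.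

Step 3
Reactants: 5 (2E,6E,8R)-8-hydroxy-3,7-dimethylundeca-2,6,10-trien-1-yl acetate
Product: 6 (2E,6E,8R)-8-hydroxy-3,7,11-trimethyldodeca-2,6,10-trien-1-yl acetate
Conditions: second-generation Grubbs catalyst (H2IMes)(PCy3)Cl2Ru=CHPh (5 mol %), 2-methyl-2-butene/CH2Cl2, 25–40 °C
Reagents that add atoms: 2-methyl-2-butene, CC=C(C)C
Why: Olefin cross-metathesis of the only monosubstituted alkene with excess 2-methyl-2-butene should turn the allyl group into the prenyl terminus, the trisubstituted alkenes and the C8′ stereocenter being left untouched.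

Step 4
Reactants: 7 methyl 2-fluoro-6-methylbenzoate; 8 methyl phenyl sulfone
Product: 9 1-(2-fluoro-6-methylphenyl)-2-(phenylsulfonyl)ethan-1-one
Conditions: 8 (2.1 equiv), n-BuLi (2.1 equiv), THF, −78 to 0 °C; then 7, −78 to 25 °C; 1 M HCl
Reagents that add atoms: none
Why: Claisen-type acylation of the α-sulfonyl carbanion by the ester should stop at the ketone because the second equivalent of carbanion converts the acidic β-keto sulfone into its unreactive enolate.

Step 5
Reactants: 9 1-(2-fluoro-6-methylphenyl)-2-(phenylsulfonyl)ethan-1-one; 6 (2E,6E,8R)-8-hydroxy-3,7,11-trimethyldodeca-2,6,10-trien-1-yl acetate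
Product: 10 (4E,8E,10R)-1-(2-fluoro-6-methylphenyl)-10-hydroxy-5,9,13-trimethyl-2-(phenylsulfonyl)tetradeca-4,8,12-trien-1-one (both C2 epimers)
Conditions: 9, NaH, THF, 0 °C; then 6, Pd(PPh3)4 (5 mol %), THF, 50 °C
Reagents that add atoms: none
Why: Tsuji–Trost allylic alkylation, in which zerovalent palladium ionises the allylic acetate and the soft sulfonyl-stabilised enolate attacks the π-allyl complex at its primary terminus, should form the C2–C1′ bond with retention of the 2′E geometry and tolerate the free C8′ hydroxyl.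

Step 6
Reactants: 10 (4E,8E,10R)-1-(2-fluoro-6-methylphenyl)-10-hydroxy-5,9,13-trimethyl-2-(phenylsulfonyl)tetradeca-4,8,12-trien-1-one
Product: 11 (4E,8E,10R)-1-(2-fluoro-6-methylphenyl)-10-hydroxy-5,9,13-trimethyltetradeca-4,8,12-trien-1-one
Conditions: SmI2 (2.5 equiv), THF/MeOH, −78 °C
Reagents that add atoms: none
Why: Reductive desulfonylation of a β-keto sulfone by single-electron transfer should expel benzenesulfinate from the ketyl and give, after protonation of the samarium enolate by MeOH, the ketone, with aryl fluoride, alkenes and the free alcohol inert at −78 °C.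

Step 7
Reactants: 11 (4E,8E,10R)-1-(2-fluoro-6-methylphenyl)-10-hydroxy-5,9,13-trimethyltetradeca-4,8,12-trien-1-one
Product: 13 2-[(2E,6E,8R)-8-hydroxy-3,7,11-trimethyldodeca-2,6,10-trien-1-yl]-4-methyl-1-benzofuran-3(2H)-one (both C2 epimers), via α-hydroxy ketone dipotassium alkoxide 12 (not isolated)
Conditions: KN(SiMe3)2 (2.2 equiv), THF, −78 °C; (1S)-(+)-(10-camphorsulfonyl)oxaziridine (1.0 equiv), −78 °C; then −78 to 25 °C under argon; AcOH
Reagents that add atoms: (1S)-(+)-(10-camphorsulfonyl)oxaziridine, CC1(C)[C@@H]2CC[C@]13CS(=O)(=O)N4O[C@@]34C2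
Why: KN(SiMe3)2 forms the C8′ alkoxide and the only possible enolate (at C2), which attacks the oxaziridine oxygen (Davis enolate hydroxylation) to give the C2 alkoxide 12 and a ketimine by-product that is inert toward enolates. On warming, this alkoxide adds to C7a, ipso to fluorine and ortho to the C3 ketone, and fluoride leaves from the Meisenheimer intermediate, an intramolecular SNAr of the type known for base-mediated closure of 2-fluoroaryl ketones bearing an α-oxygen nucleophile to benzofuran-3(2H)-ones. Ring B closes in the 5-exo-trig mode by forming the O1–C7a bond. C2 is formed without control and is set again in step 8, so no stereocontrol is needed here. The step needs O-arylation by the C2 oxygen and not by the C8′ alkoxide, and attack at one ring carbon only: C7a alone carries a leaving group activated by the ortho carbonyl, and only the C2 oxygen reaches it through a five-membered transition state. The C8′ alkoxide then acts as internal base and stores the product as its enolate until the acetic acid quench, and because exactly one equivalent of oxidant is consumed at −78 °C this enolate is not oxidised further.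

Step 8
Reactants: 13 2-[(2E,6E,8R)-8-hydroxy-3,7,11-trimethyldodeca-2,6,10-trien-1-yl]-4-methyl-1-benzofuran-3(2H)-one
Product: 14 (2R)-2-hydroxy-2-[(2E,6E,8R)-8-hydroxy-3,7,11-trimethyldodeca-2,6,10-trien-1-yl]-4-methyl-1-benzofuran-3(2H)-one
Conditions: NaN(SiMe3)2 (2.1 equiv), THF, −78 °C; [(8,8-dichlorocamphoryl)sulfonyl]oxaziridine (1.3 equiv, the antipode that gives the 2R hemiketal), −78 °C; AcOH in THF, −78 °C
Reagents that add atoms: [(8,8-dichlorocamphoryl)sulfonyl]oxaziridine (drawn without its configuration), CC1(C)C2CCC13CS(=O)(=O)N4OC34C2(Cl)Cl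
Why: Davis asymmetric enolate hydroxylation of the sodium enolate (a 3-oxidobenzofuran) should place oxygen on the face selected by the camphor-derived reagent, by analogy with 2-alkyl-1-tetralone enolates (both antipodes of the reagent are available, and the one that gives the 2R hemiketal is chosen by trial), and protonation at −78 °C before warming should limit ring–chain epimerisation.

**Compound list**

1 | geranyl acetate, (2E)-3,7-dimethylocta-2,6-dien-1-yl acetate | CC(C)=CCC/C(C)=C/COC(C)=O | starting material
2 | (2E,6E)-8-hydroxy-3,7-dimethylocta-2,6-dien-1-yl acetate | OC/C(C)=C/CC/C(C)=C/COC(C)=O | intermediate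
3 | (2E,6E)-3,7-dimethyl-8-oxoocta-2,6-dien-1-yl acetate | O=C/C(C)=C/CC/C(C)=C/COC(C)=O | intermediate
4 | O-diisopinocampheylboryl ether (borinate) of compound 5 | C=CC[C@@H](OB([C@@H]1[C@@H](C)[C@@H]2C[C@H](C1)C2(C)C)[C@@H]1[C@@H](C)[C@@H]2C[C@H](C1)C2(C)C)/C(C)=C/CC/C(C)=C/COC(C)=O | intermediate
5 | (2E,6E,8R)-8-hydroxy-3,7-dimethylundeca-2,6,10-trien-1-yl acetate | C=CC[C@@H](O)/C(C)=C/CC/C(C)=C/COC(C)=O | intermediate
6 | (2E,6E,8R)-8-hydroxy-3,7,11-trimethyldodeca-2,6,10-trien-1-yl acetate | CC(C)=CC[C@@H](O)/C(C)=C/CC/C(C)=C/COC(C)=O | intermediate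
7 | methyl 2-fluoro-6-methylbenzoate | COC(=O)c1c(C)cccc1F | starting material
8 | methyl phenyl sulfone | CS(=O)(=O)c1ccccc1 | starting material
9 | 1-(2-fluoro-6-methylphenyl)-2-(phenylsulfonyl)ethan-1-one | Cc1cccc(F)c1C(=O)CS(=O)(=O)c1ccccc1 | intermediate
10 | (4E,8E,10R)-1-(2-fluoro-6-methylphenyl)-10-hydroxy-5,9,13-trimethyl-2-(phenylsulfonyl)tetradeca-4,8,12-trien-1-one (both C2 epimers) | CC(C)=CC[C@@H](O)/C(C)=C/CC/C(C)=C/CC(C(=O)c1c(C)cccc1F)S(=O)(=O)c1ccccc1 | intermediate
11 | (4E,8E,10R)-1-(2-fluoro-6-methylphenyl)-10-hydroxy-5,9,13-trimethyltetradeca-4,8,12-trien-1-one | CC(C)=CC[C@@H](O)/C(C)=C/CC/C(C)=C/CCC(=O)c1c(C)cccc1F | intermediate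
12 | dipotassium alkoxide of (4E,8E,10R)-1-(2-fluoro-6-methylphenyl)-2,10-dihydroxy-5,9,13-trimethyltetradeca-4,8,12-trien-1-one (both C2 epimers) | CC(C)=CC[C@@H]([O-])/C(C)=C/CC/C(C)=C/CC([O-])C(=O)c1c(C)cccc1F.[K+].[K+] | intermediate
13 | 2-[(2E,6E,8R)-8-hydroxy-3,7,11-trimethyldodeca-2,6,10-trien-1-yl]-4-methyl-1-benzofuran-3(2H)-one (both C2 epimers) | CC(C)=CC[C@@H](O)/C(C)=C/CC/C(C)=C/CC1Oc2cccc(C)c2C1=O | intermediate
14 | (2R)-2-hydroxy-2-[(2E,6E,8R)-8-hydroxy-3,7,11-trimethyldodeca-2,6,10-trien-1-yl]-4-methyl-1-benzofuran-3(2H)-one | CC(C)=CC[C@@H](O)/C(C)=C/CC/C(C)=C/C[C@@]1(O)Oc2cccc(C)c2C1=O | target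

**Step count and risks**

Total step count: 8. Longest linear sequence: 7 (steps 1, 2, 3, 5, 6, 7, 8).

Steps most likely to fail:

Step 8. The sodium hemiketal alkoxide may open to the phenoxide of the 1,2-diketone and re-close before the quench, or the planar enolate may be oxidised with weak facial discrimination; either process erodes the C2 configuration. The fallback sets out from 13 and comes back at 14. Hydroxylation without stereocontrol by enolate autoxidation (O2, P(OEt)3, Cs2CO3, DMF, 0 °C, the hydroperoxide being reduced in the flask by the phosphite) would give the C2-epimeric hemiketal mixture F1. Because C8′ is fixed, its two components are diastereomers and would be separated by preparative HPLC under neutral conditions, the 2R isomer being 14. The 2S isomer would be returned to the equilibrium mixture by ring–chain equilibration (catalytic Et3N) and recycled.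

Step 7. Ipso substitution at C7a may be slow because the di-ortho-substituted aryl ketone is twisted out of conjugation, which leaves the α-alkoxy ketone time to isomerise by α-ketol shift or to fragment. The fallback sets out from 6 and comes back at 13; it closes the same O1–C7a bond by copper catalysis in the bromo series. Methyl 2-bromo-6-methylbenzoate F2 would be acylated with lithiated 8 to 1-(2-bromo-6-methylphenyl)-2-(phenylsulfonyl)ethan-1-one F3. Allylation of F3 with 6 (Pd(PPh3)4, 25 °C, where the hindered aryl bromide should react more slowly than the allylic acetate) would give the bromo β-keto sulfone F4. SmI2 would give the bromo ketone F5. Enolate hydroxylation (KN(SiMe3)2, oxaziridine, −78 °C, AcOH quench at −78 °C) would give the isolated α-hydroxy ketone F6. Intramolecular Ullmann O-arylation (CuI, 1,10-phenanthroline, Cs2CO3, toluene, 80 °C) would then give 13.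

Step 5. The π-allylpalladium intermediate may lose the 2′E geometry by π–σ–π isomerisation or be attacked at its tertiary terminus, giving isomers that are hard to remove. The fallback sets out from 6 and comes back at 10. Methanolysis (K2CO3, MeOH) would give (2E,6E,8R)-3,7,11-trimethyldodeca-2,6,10-triene-1,8-diol F7. Appel bromination of the primary allylic hydroxyl (CBr4, PPh3, CH2Cl2, −30 °C) would give (2E,6E,8R)-1-bromo-3,7,11-trimethyldodeca-2,6,10-trien-8-ol F8. Direct SN2 alkylation of the sodium enolate of 9 with F8 (NaH, THF/DMF, 0 °C) would fix geometry and regiochemistry and give 10.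

Further compounds
F1 | step 8 | (2RS)-2-hydroxy-2-[(2E,6E,8R)-8-hydroxy-3,7,11-trimethyldodeca-2,6,10-trien-1-yl]-4-methyl-1-benzofuran-3(2H)-one (mixture of C2 epimers) | CC(C)=CC[C@@H](O)/C(C)=C/CC/C(C)=C/CC1(O)Oc2cccc(C)c2C1=O
F2 | step 7 | methyl 2-bromo-6-methylbenzoate | COC(=O)c1c(C)cccc1Br
F3 | step 7 | 1-(2-bromo-6-methylphenyl)-2-(phenylsulfonyl)ethan-1-one | Cc1cccc(Br)c1C(=O)CS(=O)(=O)c1ccccc1
F4 | step 7 | (4E,8E,10R)-1-(2-bromo-6-methylphenyl)-10-hydroxy-5,9,13-trimethyl-2-(phenylsulfonyl)tetradeca-4,8,12-trien-1-one (both C2 epimers) | CC(C)=CC[C@@H](O)/C(C)=C/CC/C(C)=C/CC(C(=O)c1c(C)cccc1Br)S(=O)(=O)c1ccccc1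
F5 | step 7 | (4E,8E,10R)-1-(2-bromo-6-methylphenyl)-10-hydroxy-5,9,13-trimethyltetradeca-4,8,12-trien-1-one | CC(C)=CC[C@@H](O)/C(C)=C/CC/C(C)=C/CCC(=O)c1c(C)cccc1Br
F6 | step 7 | (4E,8E,10R)-1-(2-bromo-6-methylphenyl)-2,10-dihydroxy-5,9,13-trimethyltetradeca-4,8,12-trien-1-one (both C2 epimers) | CC(C)=CC[C@@H](O)/C(C)=C/CC/C(C)=C/CC(O)C(=O)c1c(C)cccc1Br
F7 | step 5 | (2E,6E,8R)-3,7,11-trimethyldodeca-2,6,10-triene-1,8-diol | CC(C)=CC[C@@H](O)/C(C)=C/CC/C(C)=C/CO
F8 | step 5 | (2E,6E,8R)-1-bromo-3,7,11-trimethyldodeca-2,6,10-trien-8-ol | CC(C)=CC[C@@H](O)/C(C)=C/CC/C(C)=C/CBr
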